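**Retrosynthetic overview** (carotenoid numbering; ring A = oxo ring C1–C6, ring B = hydroxy ring C1'–C6')

1. The target, (3'S,6E,6'E)-3'-hydroxy-4',5'-didehydro-4,5'-retro-β,β-caroten-3-one, is cut last at ring B (C5'–C6' bond, H on C7') together with the C7'–C8' bond. A C30 polyenyl iodide carrying ring A and a C10 (Z)-bromo-enyne are joined in one pot: Sonogashira coupling, then 6-exo-dig alkyne carbopalladation with hydride capture.
2. Enabling feature: in ring B the exocyclic C6'=C7' bond lies between the endocyclic C4'=C5'(CH3) alkene and the quaternary C1'(CH3)2, with H on C7' cis to C5' and C8' cis to C1'. That is the imprint of syn addition of a C5' alkenylpalladium and a hydride across a C6'≡C7' triple bond tethered through C1'–C2'–C3'; C1' carries no hydrogen, so the alkyne cannot slip to an allene.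
3. The C30 iodide comes from a Wittig reaction at C14=C15 between a C19 keto-aldehyde (ring A, C7–C14) and a C11 iodo-tetraenyl phosphonium salt (C15–C8'); both derive from one iodotrienal.
4. Ring A is closed earlier by the same coupling/cyclisation of the bromo-enyne with the iodotrienal, then desilylated and oxidised with MnO2 to the C3 ketone. The C3' stereocentre comes from a Noyori transfer hydrogenation.
5. Order of ring formation: ring A (step 11), then ring B last (step 17).

Key step: step 17

Remark: all chain double bonds of the target are read as E and C3' as S; all polyenes are handled under argon in the dark.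

**Route**

Step 1
Reactants: 1 methyl 3,3-dimethylpent-4-enoate
Product: 2 N-methoxy-N,3,3-trimethylpent-4-enamide
Conditions: MeNH(OMe)·HCl, iPrMgCl, THF, −20 to 0 °C
Reagents that add atoms: N,O-dimethylhydroxylamine hydrochloride, CNOC.Cl
Why: Direct aminolysis of the ester by the magnesium amide (Weinreb amide formation) should leave the neopentyl vinyl group untouched.

Step 2
Reactants: 2 N-methoxy-N,3,3-trimethylpent-4-enamide
Product: 3 3,3-dimethyloct-1-en-6-yn-5-one
Conditions: CH3C≡CMgBr, THF, 0 °C; aq. NH4Cl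
Reagents that add atoms: 1-propynylmagnesium bromide, CC#C[Mg]Br
Why: Alkynyl Grignard addition to a Weinreb amide should stop at the ketone through the chelated tetrahedral intermediate.

Step 3
Reactants: 3 3,3-dimethyloct-1-en-6-yn-5-one
Product: 4 (5S)-3,3-dimethyloct-1-en-6-yn-5-ol
Conditions: RuCl[(S,S)-TsDPEN](p-cymene) (1 mol %), KOH (2 mol %), iPrOH, rt
Reagents that add atoms: none
Why: Noyori asymmetric transfer hydrogenation of an alkynyl ketone; the (S,S)-catalyst places the alkynyl group in the CH/π pocket and should deliver hydride to the face that gives the (S)-carbinol, the future C3'.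

Step 4
Reactants: 4 (5S)-3,3-dimethyloct-1-en-6-yn-5-ol
Product: 6 (5S,6Z)-7-bromo-3,3-dimethylocta-1,6-dien-5-ol, via cyclic alkenylaluminate 5 (not isolated)
Conditions: NaAlH2(OCH2CH2OMe)2 (Red-Al), THF, 0 °C to rt; then NBS, −78 °C; aq. Rochelle salt
Reagents that add atoms: N-bromosuccinimide, O=C1CCC(=O)N1Br
Why: Hydroxyl-directed trans-hydroalumination of the propargylic alcohol puts aluminium on the distal alkyne carbon inside a five-membered aluminate, and bromodealumination with retention should give the (Z)-bromoalkene without touching the stereocentre.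

Step 5
Reactants: 6 (5S,6Z)-7-bromo-3,3-dimethylocta-1,6-dien-5-ol
Product: 7 tert-butyl{[(5S,6Z)-7-bromo-3,3-dimethylocta-1,6-dien-5-yl]oxy}dimethylsilane
Conditions: TBSCl, imidazole, DMF, rt
Reagents that add atoms: tert-butyldimethylsilyl chloride, CC(C)(C)[Si](C)(C)Cl
Why: Standard silylation of a secondary allylic alcohol protects the future C3' oxygen against palladium alkoxide and ionisation chemistry.

Step 6
Reactants: 7 tert-butyl{[(5S,6Z)-7-bromo-3,3-dimethylocta-1,6-dien-5-yl]oxy}dimethylsilane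
Product: 9 (4S,5Z)-6-bromo-4-[(tert-butyldimethylsilyl)oxy]-2,2-dimethylhept-5-enal, via secondary ozonide 8 (not isolated)
Conditions: O3, CH2Cl2, −78 °C (Sudan Red 7B end point); then PPh3, −78 °C to rt
Reagents that add atoms: ozone, [O-][O+]=O
Why: Ozonolysis should cleave the electron-rich monosubstituted vinyl group well before the bromine-deactivated trisubstituted alkene when the ozone dose is limited by the dye end point.

Step 7
Reactants: 9 (4S,5Z)-6-bromo-4-[(tert-butyldimethylsilyl)oxy]-2,2-dimethylhept-5-enal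
Product: 10 tert-butyl{[(5S,6Z)-7-bromo-3,3-dimethyloct-6-en-1-yn-5-yl]oxy}dimethylsilane
Conditions: dimethyl (1-diazo-2-oxopropyl)phosphonate, K2CO3, MeOH, 0 °C to rt
Reagents that add atoms: dimethyl (1-diazo-2-oxopropyl)phosphonate, COP(=O)(OC)C(=[N+]=[N-])C(C)=O
Why: Seyferth–Gilbert homologation with the Ohira–Bestmann reagent suits a non-enolisable neopentyl aldehyde and should give the terminal alkyne on the quaternary carbon (future C6' on C1').

Step 8
Reactants: 11 (E)-pent-2-en-4-yn-1-ol
Product: 13 (2E,4E)-5-iodo-4-methylpenta-2,4-dien-1-ol, via alkenylalane 12 (not isolated)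
Conditions: AlMe3 (3 equiv), Cp2ZrCl2 (0.25 equiv), CH2Cl2, 0 °C to rt; then I2, THF, −30 °C; aq. K2CO3
Reagents that add atoms: trimethylaluminium, C[Al](C)C; iodine, II
Why: Negishi zirconium-catalysed carboalumination adds methyl and aluminium syn across the terminal alkyne with aluminium at the terminus, and iodinolysis with retention should give the (E)-iodoalkene.

Step 9
Reactants: 13 (2E,4E)-5-iodo-4-methylpenta-2,4-dien-1-ol
Product: 14 (2E,4E)-5-iodo-4-methylpenta-2,4-dienal
Conditions: MnO2, CH2Cl2, rt, dark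
Reagents that add atoms: none
Why: MnO2 oxidation of a primary allylic alcohol should give the dienal without touching the alkenyl iodide.

Step 10
Reactants: 14 (2E,4E)-5-iodo-4-methylpenta-2,4-dienal
Product: 15 (2E,4E,6E)-7-iodo-2,6-dimethylhepta-2,4,6-trienal
Conditions: Ph3P=C(CH3)CHO, toluene, 80 °C, dark
Reagents that add atoms: 2-(triphenyl-λ5-phosphanylidene)propanal, CC(C=O)=P(c1ccccc1)(c1ccccc1)c1ccccc1
Why: Wittig olefination with a stabilised formyl ylide should give the (E)-α-methyl enal, and the α-branched product is too unreactive to be homologated again.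

Step 11
Reactants: 10 tert-butyl{[(5S,6Z)-7-bromo-3,3-dimethyloct-6-en-1-yn-5-yl]oxy}dimethylsilane; 15 (2E,4E,6E)-7-iodo-2,6-dimethylhepta-2,4,6-trienal
Product: 17 (2E,4E,6E,8E)-8-[(4S)-4-[(tert-butyldimethylsilyl)oxy]-2,6,6-trimethylcyclohex-2-en-1-ylidene]-2,6-dimethylocta-2,4,6-trienal, via bromo-ynyl trienal 16 (not isolated)
Conditions: Pd(PPh3)4 (5 mol %), CuI (10 mol %), Et3N, THF, rt, dark; then HCO2H (3 equiv, Et3N in excess), 60 °C
Reagents that add atoms: none
Why: Sonogashira coupling should take the alkenyl iodide of 15 in preference to the trisubstituted bromide, and on warming with formate the bromide undergoes 6-exo-dig cyclic carbopalladation of the alkyne with hydride capture, which closes ring A and fixes the exocyclic geometry by syn addition.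

Step 12
Reactants: 17 (2E,4E,6E,8E)-8-[(4S)-4-[(tert-butyldimethylsilyl)oxy]-2,6,6-trimethylcyclohex-2-en-1-ylidene]-2,6-dimethylocta-2,4,6-trienal
Product: 18 (2E,4E,6E,8E)-8-[(4S)-4-hydroxy-2,6,6-trimethylcyclohex-2-en-1-ylidene]-2,6-dimethylocta-2,4,6-trienal
Conditions: n-Bu4NF, AcOH (1:1), THF, 0 °C to rt
Reagents that add atoms: none
Why: Acetic acid-buffered fluoride desilylation should free the ring alcohol without base-induced reactions of the polyenal.

Step 13
Reactants: 18 (2E,4E,6E,8E)-8-[(4S)-4-hydroxy-2,6,6-trimethylcyclohex-2-en-1-ylidene]-2,6-dimethylocta-2,4,6-trienal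
Product: 19 (2E,4E,6E,8E)-2,6-dimethyl-8-(2,6,6-trimethyl-4-oxocyclohex-2-en-1-ylidene)octa-2,4,6-trienal
Conditions: MnO2, CH2Cl2, rt, dark
Reagents that add atoms: none
Why: The ring carbinol is allylic to the whole polyene, so MnO2 should oxidise it to the C3 ketone of ring A; the stereocentre used here is deliberately destroyed.

Step 14
Reactants: 15 (2E,4E,6E)-7-iodo-2,6-dimethylhepta-2,4,6-trienal
Product: 20 (4E,6E,8E)-9-iodo-4,8-dimethylnona-1,4,6,8-tetraen-3-ol (racemic)
Conditions: CH2=CHMgBr, THF, −78 °C; aq. NH4Cl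
Reagents that add atoms: vinylmagnesium bromide, C=C[Mg]Br
Why: Grignard 1,2-addition to the enal at low temperature should give the vinyl carbinol without iodine–magnesium exchange.

Step 15
Reactants: 20 (4E,6E,8E)-9-iodo-4,8-dimethylnona-1,4,6,8-tetraen-3-ol
Product: 21 [(2E,4E,6E,8E)-9-iodo-4,8-dimethylnona-2,4,6,8-tetraen-1-yl]triphenylphosphonium bromide
Conditions: Ph3P·HBr, MeOH, 0 °C to rt, dark
Reagents that add atoms: triphenylphosphine hydrobromide, [Br-].c1ccc(cc1)[PH+](c1ccccc1)c1ccccc1
Why: Acid ionisation of the vinyl carbinol to a polyenyl cation and capture by triphenylphosphine at the unhindered terminus (allylic transposition, the classical route to carotenoid Wittig salts) should give the conjugated (E)-phosphonium salt.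

Step 16
Reactants: 19 (2E,4E,6E,8E)-2,6-dimethyl-8-(2,6,6-trimethyl-4-oxocyclohex-2-en-1-ylidene)octa-2,4,6-trienal; 21 [(2E,4E,6E,8E)-9-iodo-4,8-dimethylnona-2,4,6,8-tetraen-1-yl]triphenylphosphonium bromide
Product: 23 (4E)-4-[(2E,4E,6E,8E,10E,12E,14E,16E)-17-iodo-3,7,12,16-tetramethylheptadeca-2,4,6,8,10,12,14,16-octaen-1-ylidene]-3,5,5-trimethylcyclohex-2-en-1-one, via phosphorus ylide 22 (not isolated)
Conditions: NaOMe, MeOH/CH2Cl2, 0 °C to rt, dark; then heptane, 80 °C
Reagents that add atoms: none
Why: Wittig olefination of the aldehyde (the conjugated ketone is much less electrophilic) with the semistabilised polyenyl ylide forms C14=C15, and any Z isomer at this unhindered disubstituted bond should equilibrate thermally to E as is usual in carotenoid Wittig reactions.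

Step 17
Reactants: 23 (4E)-4-[(2E,4E,6E,8E,10E,12E,14E,16E)-17-iodo-3,7,12,16-tetramethylheptadeca-2,4,6,8,10,12,14,16-octaen-1-ylidene]-3,5,5-trimethylcyclohex-2-en-1-one; 10 tert-butyl{[(5S,6Z)-7-bromo-3,3-dimethyloct-6-en-1-yn-5-yl]oxy}dimethylsilane
Product: 25 (3'S,6E,6'E)-3'-[(tert-butyldimethylsilyl)oxy]-4',5'-didehydro-4,5'-retro-β,β-caroten-3-one, via C40 bromo-enyne 24 (not isolated)
Conditions: Pd(PPh3)4 (10 mol %), CuI (10 mol %), Et3N, THF, rt, dark; then HCO2H (3 equiv, Et3N in excess), 60 °C
Reagents that add atoms: none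
Why: Zerovalent palladium inserts first into the C8'–I bond of 23 at room temperature and the copper acetylide of 10 is transferred, so reductive elimination forms the C7'–C8' bond while the trisubstituted C5'–Br bond is untouched (Sonogashira coupling). On warming with triethylammonium formate the same catalyst inserts into C5'–Br, the alkenylpalladium adds syn across the C6'≡C7' triple bond, and formate-derived hydride replaces palladium on C7' with retention; the closest known type is the cyclic carbopalladation of alkynes with hydride capture from formate. Ring B closes in the 6-exo-dig mode through the new C5'–C6' bond, since the 7-endo alternative would put a trans double bond into the ring. No stereocentre is formed: C3' (S) comes unchanged from step 3, C4'=C5' is cis in the ring because the bromide is Z, and C6'=C7' has H cis to C5' and C8' cis to C1' (6'E) because syn addition is followed by retentive C–H reductive elimination. The step needs iodide-over-bromide chemoselectivity, secured by the reactivity gap between a polyenyl iodide and a trisubstituted alkenyl bromide at room temperature. It also needs cyclisation to outrun hydride capture of the first alkenylpalladium, secured by the six-membered intramolecular insertion and the Thorpe–Ingold effect of the C1' gem-dimethyl group.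

Step 18
Reactants: 25 (3'S,6E,6'E)-3'-[(tert-butyldimethylsilyl)oxy]-4',5'-didehydro-4,5'-retro-β,β-caroten-3-one
Product: 26 (3'S,6E,6'E)-3'-hydroxy-4',5'-didehydro-4,5'-retro-β,β-caroten-3-one
Conditions: n-Bu4NF, AcOH (1:1), THF, 0 °C, dark
Reagents that add atoms: none
Why: Buffered fluoride desilylation should free the C3' alcohol without ionising the polyenylic carbinol or enolising the ring A dienone.

**Compound list**

1 | methyl 3,3-dimethylpent-4-enoate | C=CC(C)(C)CC(=O)OC | starting material
2 | N-methoxy-N,3,3-trimethylpent-4-enamide | C=CC(C)(C)CC(=O)N(C)OC | intermediate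
3 | 3,3-dimethyloct-1-en-6-yn-5-one | C=CC(C)(C)CC(=O)C#CC | intermediate
4 | (5S)-3,3-dimethyloct-1-en-6-yn-5-ol | CC#C[C@@H](O)CC(C)(C)C=C | intermediate
5 | cyclic alkenylaluminate (sodium 2,5-dihydro-1,2-oxaluminol-2-uide with two 2-methoxyethoxy groups on Al, methyl on the Al-bound alkene carbon) | [Na+].CC1=C[C@H](CC(C)(C)C=C)O[Al-]1(OCCOC)OCCOC | intermediate
6 | (5S,6Z)-7-bromo-3,3-dimethylocta-1,6-dien-5-ol | C/C(Br)=C/[C@@H](O)CC(C)(C)C=C | intermediate
7 | tert-butyl{[(5S,6Z)-7-bromo-3,3-dimethylocta-1,6-dien-5-yl]oxy}dimethylsilane | C/C(Br)=C/[C@@H](O[Si](C)(C)C(C)(C)C)CC(C)(C)C=C | intermediate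
8 | secondary ozonide of 7 (1,2,4-trioxolane on the former vinyl group, epimer mixture at the trioxolane carbon) | C/C(Br)=C/[C@@H](O[Si](C)(C)C(C)(C)C)CC(C)(C)C1OCOO1 | intermediate
9 | (4S,5Z)-6-bromo-4-[(tert-butyldimethylsilyl)oxy]-2,2-dimethylhept-5-enal | C/C(Br)=C/[C@@H](O[Si](C)(C)C(C)(C)C)CC(C)(C)C=O | intermediate
10 | tert-butyl{[(5S,6Z)-7-bromo-3,3-dimethyloct-6-en-1-yn-5-yl]oxy}dimethylsilane | C/C(Br)=C/[C@@H](O[Si](C)(C)C(C)(C)C)CC(C)(C)C#C | intermediate
11 | (E)-pent-2-en-4-yn-1-ol | C#C/C=C/CO | starting material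
12 | alkenylalane (dimethylaluminium alkoxide of (2E,4E)-5-(dimethylalumanyl)-4-methylpenta-2,4-dien-1-ol) | C[Al](C)/C=C(C)/C=C/CO[Al](C)C | intermediate
13 | (2E,4E)-5-iodo-4-methylpenta-2,4-dien-1-ol | I/C=C(C)/C=C/CO | intermediate
14 | (2E,4E)-5-iodo-4-methylpenta-2,4-dienal | I/C=C(C)/C=C/C=O | intermediate
15 | (2E,4E,6E)-7-iodo-2,6-dimethylhepta-2,4,6-trienal | I/C=C(C)/C=C/C=C(C)/C=O | intermediate
16 | (2E,4E,6E,12S,13Z)-14-bromo-12-[(tert-butyldimethylsilyl)oxy]-2,6,10,10-tetramethylpentadeca-2,4,6,13-tetraen-8-ynal | O=C/C(C)=C/C=C/C(C)=C/C#CC(C)(C)C[C@H](O[Si](C)(C)C(C)(C)C)/C=C(/C)Br | intermediate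
17 | (2E,4E,6E,8E)-8-[(4S)-4-[(tert-butyldimethylsilyl)oxy]-2,6,6-trimethylcyclohex-2-en-1-ylidene]-2,6-dimethylocta-2,4,6-trienal | O=C/C(C)=C/C=C/C(C)=C/C=C1/C(C)=C[C@@H](O[Si](C)(C)C(C)(C)C)CC1(C)C | intermediate
18 | (2E,4E,6E,8E)-8-[(4S)-4-hydroxy-2,6,6-trimethylcyclohex-2-en-1-ylidene]-2,6-dimethylocta-2,4,6-trienal | O=C/C(C)=C/C=C/C(C)=C/C=C1/C(C)=C[C@@H](O)CC1(C)C | intermediate
19 | (2E,4E,6E,8E)-2,6-dimethyl-8-(2,6,6-trimethyl-4-oxocyclohex-2-en-1-ylidene)octa-2,4,6-trienal | O=C/C(C)=C/C=C/C(C)=C/C=C1/C(C)=CC(=O)CC1(C)C | intermediate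
20 | (4E,6E,8E)-9-iodo-4,8-dimethylnona-1,4,6,8-tetraen-3-ol (racemic) | C=CC(O)/C(C)=C/C=C/C(C)=C/I | intermediate
21 | [(2E,4E,6E,8E)-9-iodo-4,8-dimethylnona-2,4,6,8-tetraen-1-yl]triphenylphosphonium bromide | [Br-].I/C=C(C)/C=C/C=C(C)/C=C/C[P+](c1ccccc1)(c1ccccc1)c1ccccc1 | intermediate
22 | phosphorus ylide of 21 | I/C=C(C)/C=C/C=C(C)/C=C/C=P(c1ccccc1)(c1ccccc1)c1ccccc1 | intermediate
23 | (4E)-4-[(2E,4E,6E,8E,10E,12E,14E,16E)-17-iodo-3,7,12,16-tetramethylheptadeca-2,4,6,8,10,12,14,16-octaen-1-ylidene]-3,5,5-trimethylcyclohex-2-en-1-one (C30 keto-iodide, iodine on C8') | CC1=CC(=O)CC(C)(C)\C1=C/C=C(C)/C=C/C=C(C)/C=C/C=C/C(C)=C/C=C/C(C)=C/I | intermediate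
24 | C40 bromo-enyne: 23 with iodine replaced by the alkynyl carbon of 10 (C7'≡C6' triple bond, C1' gem-dimethyl, C3' OTBS (S), (Z)-C4'=C5'(CH3)Br) | CC1=CC(=O)CC(C)(C)\C1=C/C=C(C)/C=C/C=C(C)/C=C/C=C/C(C)=C/C=C/C(C)=C/C#CC(C)(C)C[C@H](O[Si](C)(C)C(C)(C)C)/C=C(/C)Br | intermediate
25 | (3'S,6E,6'E)-3'-[(tert-butyldimethylsilyl)oxy]-4',5'-didehydro-4,5'-retro-β,β-caroten-3-one | CC1=CC(=O)CC(C)(C)\C1=C/C=C(C)/C=C/C=C(C)/C=C/C=C/C(C)=C/C=C/C(C)=C/C=C1/C(C)=C[C@@H](O[Si](C)(C)C(C)(C)C)CC1(C)C | intermediate
26 | (3'S,6E,6'E)-3'-hydroxy-4',5'-didehydro-4,5'-retro-β,β-caroten-3-one | CC1=CC(=O)CC(C)(C)\C1=C/C=C(C)/C=C/C=C(C)/C=C/C=C/C(C)=C/C=C/C(C)=C/C=C1/C(C)=C[C@@H](O)CC1(C)C | target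

**Step count and risks**

Total step count: 18. Longest linear sequence: 13 steps (steps 1–7, 11–13, 16–18).

Steps most likely to fail:

Step 17. The alkenylpalladium formed from the bromide may be reduced by formate before it closes the ring, palladium hydride may isomerise or partly reduce the polyene and the ring A dienone at 60 °C, and the iodide-over-bromide selectivity of the first stage may erode. The fallback closes ring B on the small fragment and joins the chain afterwards; it sets out from 10 and 23 and comes back to the route at 25. The alkyne of 10 is silylated (LiHMDS, THF, −78 °C; Me3SiCl) to tert-butyl{[(5S,6Z)-7-bromo-3,3-dimethyl-1-(trimethylsilyl)oct-6-en-1-yn-5-yl]oxy}dimethylsilane F1. Intramolecular alkyne carbopalladation with hydride capture (Pd(OAc)2, PPh3, HCO2Na, Et4NCl, DMF, 70 °C) should give tert-butyldimethyl{[(1S,4E)-3,5,5-trimethyl-4-[(trimethylsilyl)methylidene]cyclohex-2-en-1-yl]oxy}silane F2, with silicon cis to the gem-dimethyl carbon. Iododesilylation with retention (N-iodosuccinimide, MeCN, 0 °C) gives tert-butyl{[(1S,4E)-4-(iodomethylidene)-3,5,5-trimethylcyclohex-2-en-1-yl]oxy}dimethylsilane F3. Iodine–lithium exchange (t-BuLi, THF, −78 °C) followed by ZnCl2 gives the alkenylzinc chloride F4, and Negishi coupling with 23 (Pd(PPh3)4, THF, rt) forms the C7'–C8' bond with retention to give 25. Ring B is still the last ring closed.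

Step 11. The trienal may condense with the amine or be reduced during the formate stage, and the first alkenylpalladium may again be reduced before cyclisation. The fallback sets out from 15 and uses the alkenylzinc chloride F4 prepared from 10 as described for step 17: Negishi coupling (Pd(PPh3)4, THF, rt), which tolerates the aldehyde, forms the C7–C8 bond and comes back to the route at 17. This fallback makes no new compound (F0).

Step 16. The new C14=C15 bond may form with poor E/Z control that heating does not fully correct, and methoxide may trigger aldol-type reactions through the ring A ketone. The fallback replaces the phosphonium ylide by a phosphonate carbanion; it sets out from 20 and comes back at 23. PBr3 (Et2O, −20 °C) converts 20 by allylic transposition into (1E,3E,5E,7E)-9-bromo-1-iodo-2,6-dimethylnona-1,3,5,7-tetraene F5. Michaelis–Becker reaction with NaP(O)(OEt)2 (THF, 0 °C) gives diethyl [(2E,4E,6E,8E)-9-iodo-4,8-dimethylnona-2,4,6,8-tetraen-1-yl]phosphonate F6. Its sodium salt (NaHMDS, THF, −78 °C) and 19 should give 23 in an E-selective Horner–Wadsworth–Emmons reaction.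

Further compounds
F1 | step 17 | tert-butyl{[(5S,6Z)-7-bromo-3,3-dimethyl-1-(trimethylsilyl)oct-6-en-1-yn-5-yl]oxy}dimethylsilane | C/C(Br)=C/[C@@H](O[Si](C)(C)C(C)(C)C)CC(C)(C)C#C[Si](C)(C)C
F2 | step 17 | tert-butyldimethyl{[(1S,4E)-3,5,5-trimethyl-4-[(trimethylsilyl)methylidene]cyclohex-2-en-1-yl]oxy}silane | C[Si](C)(C)/C=C1/C(C)=C[C@@H](O[Si](C)(C)C(C)(C)C)CC1(C)C
F3 | step 17 | tert-butyl{[(1S,4E)-4-(iodomethylidene)-3,5,5-trimethylcyclohex-2-en-1-yl]oxy}dimethylsilane | I/C=C1/C(C)=C[C@@H](O[Si](C)(C)C(C)(C)C)CC1(C)C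
F4 | step 17 | {(E)-[(4S)-4-[(tert-butyldimethylsilyl)oxy]-2,6,6-trimethylcyclohex-2-en-1-ylidene]methyl}zinc chloride | Cl[Zn]/C=C1/C(C)=C[C@@H](O[Si](C)(C)C(C)(C)C)CC1(C)C
F0 | step 11 | none | none
F5 | step 16 | (1E,3E,5E,7E)-9-bromo-1-iodo-2,6-dimethylnona-1,3,5,7-tetraene | I/C=C(C)/C=C/C=C(C)/C=C/CBr
F6 | step 16 | diethyl [(2E,4E,6E,8E)-9-iodo-4,8-dimethylnona-2,4,6,8-tetraen-1-yl]phosphonate | I/C=C(C)/C=C/C=C(C)/C=C/CP(=O)(OCC)OCC
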